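**Assumption:** Cudraphenone D as drawn has no stereocenters, and its two prenyl alkenes have no E/Z designation, so the target is achiral and there is no enantiomer to set.

## Retrosynthetic overview
1. Remove the four phenol protecting groups last (tetra-MOM to the tetra-phenol).
2. Disconnect the diaryl ketone between the carbonyl and ring B: a 2,6-bis(MOMO)aryllithium (ring B) adds to a Weinreb amide (ring A).
3. Ring B aryllithium comes from 2-prenyl-1,3,5-tris(MOMO)benzene by a second directed lithiation. That arene comes from phloroglucinol by tris-MOM protection, then lithiation and prenylation.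
4. Ring A Weinreb amide comes from 3-hydroxybenzoate by MOM protection, carboxylate-directed C2 lithiation and prenylation, and amide formation.
5. Both benzene rings are purchased; no ring is constructed. Regiochemistry comes entirely from directed ortho-metalation.

## Route

**Step 1**
Reactants: 1 (methyl 3-hydroxybenzoate); 2 (chloromethyl methyl ether, MOMCl)
Product: 3 (methyl 3-(methoxymethoxy)benzoate)
Conditions: MOMCl, i-Pr2NEt, CH2Cl2, 0 °C to rt
Reagents that add atoms: MOMCl, COCCl
Why: Base-mediated O-alkylation of the phenol gives the MOM acetal, which is stable to the strong bases used later. No stereocenter is formed.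

**Step 2**
Reactants: 3
Product: 4 (3-(methoxymethoxy)benzoic acid)
Conditions: LiOH, THF/H2O, rt; then acidify to pH ~4 with citric acid
Reagents that add atoms: water (O); LiOH, [Li+].[OH-]
Why: Ester saponification; the MOM acetal is base-stable and survives the mild citric acid quench.

**Step 3**
Reactants: 4; 5 (prenyl bromide, 1-bromo-3-methylbut-2-ene)
Product: 6 (3-(methoxymethoxy)-2-(3-methylbut-2-en-1-yl)benzoic acid)
Conditions: s-BuLi (2.2 equiv), TMEDA, THF, –78 °C; then prenyl bromide, –78 °C to rt; citric acid workup
Reagents that add atoms: prenyl bromide, CC(C)=CCBr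
Why: Directed ortho-metalation. The lithium carboxylate and the OMOM group cooperatively direct lithiation to C2, between them, and the aryllithium is then C-alkylated by the allylic bromide (SN2).

**Step 4**
Reactants: 6; 7 (N,O-dimethylhydroxylamine hydrochloride)
Product: 8 (N-methoxy-N-methyl-3-(methoxymethoxy)-2-(3-methylbut-2-en-1-yl)benzamide, the Weinreb amide)
Conditions: EDC·HCl, HOBt, i-Pr2NEt, DMF, rt
Reagents that add atoms: MeNH(OMe)·HCl, CNOC.Cl
Why: Carbodiimide amide coupling gives a Weinreb amide, which will stop at the ketone stage on organolithium addition.

**Step 5**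
Reactants: 9 (phloroglucinol); 2 (MOMCl)
Product: 10 (1,3,5-tris(methoxymethoxy)benzene)
Conditions: NaH (3.3 equiv), MOMCl (3.3 equiv), DMF, 0 °C to rt
Reagents that add atoms: MOMCl, COCCl
Why: Triple O-alkylation of the phloroglucinol trianion gives the tris-acetal, a strongly ortho-directing arene.

**Step 6**
Reactants: 10; 5 (prenyl bromide)
Product: 11 (2-(3-methylbut-2-en-1-yl)-1,3,5-tris(methoxymethoxy)benzene)
Conditions: n-BuLi (1.05 equiv), THF, 0 °C; then CuI (10 mol%), prenyl bromide, –40 °C to rt
Reagents that add atoms: prenyl bromide, CC(C)=CCBr
Why: Lithiation occurs between two OMOM groups, and Cu catalysis favors SN2 alkylation over SN2′ (which would give a reverse prenyl group). Mono-alkylation is controlled by using 1.05 equiv of n-BuLi.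

**Step 7**
Reactants: 11; 8
Product: 12 (2,4,6-tris(MOMO)-3-prenylphenyl 3-(MOMO)-2-prenylphenyl ketone)
Conditions: n-BuLi (1.1 equiv), THF, 0 °C, 1 h; then add 8, –78 °C to 0 °C; aq. NH4Cl
Reagents that add atoms: none (the ArLi and Weinreb amide are both numbered reactants)
Why: A second directed lithiation at the equivalent C4/C6 positions of 11 (each between two OMOM groups) gives a single regioisomer. The aryllithium adds to the Weinreb amide to form a stable chelated tetrahedral intermediate, which collapses to the ketone on workup with no over-addition.

**Step 8**
Reactants: 12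
Product: 13 (Cudraphenone D)
Conditions: 3 M HCl, THF/MeOH (1:1), 45 °C
Reagents that add atoms: none (only H is added; the MOM groups leave as CH2(OMe)OH-derived fragments, in MeOH)
Why: Acid-catalyzed hydrolysis or methanolysis of all four aryl MOM acetals. The prenyl alkenes and the diaryl ketone survive dilute HCl at mild temperature, and the chelated 2-hydroxybenzophenone is the product.

## Check of target against route
- Ring A has acyl at C1, prenyl at C2 and OH at C3, which matches `CC(C)=CCc1c(O)cccc1C(=O)…`.
- Ring B has acyl at C1, OH at C2, H at C3, OH at C4, prenyl at C5 and OH at C6.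
- Ring B arises from 11 by acylation at C4/C6, which are equivalent positions, so the prenyl ends up meta to the carbonyl and flanked by two OH groups, as in the target.
- The atom balance closes at each step, and 13 is C23H26O5.
- There are no stereocenters to scramble.

## Compound list
1 | methyl 3-hydroxybenzoate | COC(=O)c1cccc(O)c1 | starting material
2 | chloromethyl methyl ether (MOMCl) | COCCl | starting material
3 | methyl 3-(methoxymethoxy)benzoate | COC(=O)c1cccc(OCOC)c1 | intermediate
4 | 3-(methoxymethoxy)benzoic acid | COCOc1cccc(C(=O)O)c1 | intermediate
5 | prenyl bromide | CC(C)=CCBr | starting material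
6 | 3-(methoxymethoxy)-2-prenylbenzoic acid | COCOc1cccc(C(=O)O)c1CC=C(C)C | intermediate
7 | N,O-dimethylhydroxylamine hydrochloride | CNOC.Cl | starting material
8 | N-methoxy-N-methyl-3-(methoxymethoxy)-2-prenylbenzamide | CON(C)C(=O)c1cccc(OCOC)c1CC=C(C)C | intermediate
9 | phloroglucinol | Oc1cc(O)cc(O)c1 | starting material
10 | 1,3,5-tris(methoxymethoxy)benzene | COCOc1cc(OCOC)cc(OCOC)c1 | intermediate
11 | 2-prenyl-1,3,5-tris(methoxymethoxy)benzene | COCOc1cc(OCOC)c(CC=C(C)C)c(OCOC)c1 | intermediate
12 | tetra-MOM benzophenone | COCOc1cccc(C(=O)c2c(OCOC)cc(OCOC)c(CC=C(C)C)c2OCOC)c1CC=C(C)C | intermediate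
13 | Cudraphenone D (achiral) | CC(C)=CCc1c(O)cccc1C(=O)c1c(O)cc(O)c(CC=C(C)C)c1O | target

**Total steps:** 8. **Longest linear sequence:** 6 (Steps 1, 2, 3, 4, 7, 8); Steps 5 and 6 form the convergent ring-B branch.

## Three steps most likely to fail
1. **Step 7 (hindered ArLi plus hindered Weinreb amide; the allylic/benzylic CH2 of the prenyl group could be deprotonated instead of the ring C–H).**
   Fallback: iodinate 11 (NIS) at C4, then generate the aryllithium by I/Li exchange (t-BuLi, –78 °C) before adding 8, which avoids the deprotonation step entirely.
2. **Step 3 (dianion C2-prenylation: low yield, SN2′ reverse-prenyl product, or wrong regiochemistry).**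
   Fallback: start from 2-bromo-3-hydroxybenzoic acid as its MOM ether and Weinreb amide. Convert the C–Br to the aryl Grignard (i-PrMgCl·LiCl), then Cu-catalyzed coupling with prenyl bromide, so regiochemistry is fixed by the bromide rather than by lithiation.
3. **Step 8 (acid-mediated prenyl cyclization of the ortho-prenylphenols to chromans, or incomplete removal of the four MOM groups).**
   Fallback: take a ring-B precursor without the prenyl group through coupling and MOM removal to the 2,4,6-trihydroxybenzophenone, then do a late-stage C-prenylation (prenyl bromide, aq. KOH/MeOH) at the single free phloroglucinol position, accepting a chromatographic separation of mono- and di-prenylated products.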